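**Plan**
Cuts: first the N-Boc and N-(2,4-dimethoxybenzyl) groups. Next, C3–C3a and N1–C7a of the 5-hydroxyindole, which leaves 1,4-benzoquinone and the secondary enamine of an arylacetaldehyde. Last, the enamine C–N bond, the bond from C3 of the 6-methoxyindole to the central benzene, and the aryl–CH2 bond of the two-carbon arm.
Enabling feature: in the 5-hydroxyindole the oxygen on C5 stands para to C7a (the carbon holding N1), C3a is the neighbour of C7a, and C4, C6 and C7 carry only hydrogen. This maps onto 1,4-benzoquinone with one carbonyl kept (C5–OH), one condensed with nitrogen (C7a) and one ring C–H replaced by the enamine carbon (C3a).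
Forward, part 1: 1,2,4,5-tetramethoxybenzene is hydroxyethylated by directed lithiation and then brominated, 6-methoxyindole is N-Boc protected and borylated at C3, and a Suzuki–Miyaura coupling joins the two halves.
Forward, part 2: the alcohol is oxidised to the aldehyde and condensed with 2,4-dimethoxybenzylamine. The pyrrole ring of the second indole, the only ring made in the route, is then closed on the quinone, and acid frees both N–H groups.
Stereochemistry: the target has no stereocentre. The enamine geometry is not fixed and adjusts through the imine tautomer.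

Key step: step 8

Assumption: 13 is drawn as its (E)-enamine tautomer, the form that reacts in step 8. In solution it is expected to exchange with imine 12, and acid makes this exchange fast, so the crude condensate is used as such.

**Route**

Step 1
Reactants: 1 1,2,4,5-tetramethoxybenzene; 2 ethylene oxide
Product: 4 2-(2,3,5,6-tetramethoxyphenyl)ethanol, via 2,3,5,6-tetramethoxyphenyllithium 3 (not isolated)
Conditions: n-BuLi (1.05 equiv), THF, 0 °C; then 2 (THF solution), −78 °C to rt; H2O quench
Reagents that add atoms: none
Why: Directed ortho-metalation works because each ring C–H of 1 lies between two methoxy groups, so one equivalent of n-BuLi should give the monolithio species 3, and aryllithium opening of the epoxide installs the two carbons that later become C3 and C2 of the hydroxyindole.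

Step 2
Reactants: 4 2-(2,3,5,6-tetramethoxyphenyl)ethanol
Product: 5 2-(4-bromo-2,3,5,6-tetramethoxyphenyl)ethanol
Conditions: NBS (1.0 equiv), dry MeCN, 0 °C, dark
Reagents that add atoms: N-bromosuccinimide, O=C1CCC(=O)N1Br
Why: In this electrophilic aromatic bromination the single remaining ring C–H is activated by four methoxy groups and should react long before the primary alcohol, while dry conditions avoid oxidative demethylation to a quinone.

Step 3
Reactants: 6 6-methoxyindole
Product: 7 tert-butyl 6-methoxyindole-1-carboxylate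
Conditions: Boc2O (1.1 equiv), DMAP (cat.), MeCN, rt
Reagents that add atoms: di-tert-butyl dicarbonate, CC(C)(C)OC(=O)OC(=O)OC(C)(C)C
Why: DMAP-catalysed N-acylation of the indole gives a carbamate that shields C2 in step 4, damps the nucleophilicity of this indole towards the quinone in step 8 and leaves in the final acid treatment.

Step 4
Reactants: 7 tert-butyl 6-methoxyindole-1-carboxylate
Product: 8 tert-butyl 6-methoxy-3-(4,4,5,5-tetramethyl-1,3,2-dioxaborolan-2-yl)indole-1-carboxylate
Conditions: B2pin2 (1.0 equiv), [Ir(OMe)(cod)]2 (1.5 mol %), 4,4'-di-tert-butyl-2,2'-bipyridine (3 mol %), THF, 60 °C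
Reagents that add atoms: bis(pinacolato)diboron, CC1(C)OB(B2OC(C)(C)C(C)(C)O2)OC1(C)C
Why: Iridium-catalysed C–H borylation is sterically governed, so with Boc shielding C2 and C7 and the methoxy group shielding C5 and C7, the heteroaryl C3–H should be borylated as is established for N-Boc indoles.

Step 5
Reactants: 5 2-(4-bromo-2,3,5,6-tetramethoxyphenyl)ethanol; 8 tert-butyl 6-methoxy-3-(4,4,5,5-tetramethyl-1,3,2-dioxaborolan-2-yl)indole-1-carboxylate
Product: 9 tert-butyl 3-[4-(2-hydroxyethyl)-2,3,5,6-tetramethoxyphenyl]-6-methoxyindole-1-carboxylate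
Conditions: Pd(OAc)2 (5 mol %), SPhos (10 mol %), K3PO4 (2 equiv), toluene/H2O (10:1), 80 °C
Reagents that add atoms: none
Why: This Suzuki–Miyaura coupling uses a bulky, electron-rich biarylphosphine suited to oxidative addition and reductive elimination at electron-rich, doubly ortho-substituted aryl bromides, the phosphate base at 80 °C should leave the indole carbamate in place, and the free alcohol is a spectator.

Step 6
Reactants: 9 tert-butyl 3-[4-(2-hydroxyethyl)-2,3,5,6-tetramethoxyphenyl]-6-methoxyindole-1-carboxylate
Product: 10 tert-butyl 6-methoxy-3-[2,3,5,6-tetramethoxy-4-(2-oxoethyl)phenyl]indole-1-carboxylate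
Conditions: Dess–Martin periodinane (1.2 equiv), CH2Cl2, 0 °C to rt
Reagents that add atoms: none
Why: Dess–Martin oxidation stops at the aldehyde under neutral, water-free conditions that leave the carbamate-deactivated indole and the aryl ethers alone, and the enolisable arylacetaldehyde is carried on without storage.

Step 7
Reactants: 10 tert-butyl 6-methoxy-3-[2,3,5,6-tetramethoxy-4-(2-oxoethyl)phenyl]indole-1-carboxylate; 11 2,4-dimethoxybenzylamine
Product: 13 tert-butyl 3-[4-[(E)-2-(2,4-dimethoxybenzylamino)ethenyl]-2,3,5,6-tetramethoxyphenyl]-6-methoxyindole-1-carboxylate, via imine tautomer 12 (not isolated)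
Conditions: 11 (1.0 equiv), 4 Å molecular sieves, CH2Cl2, rt; filtered, concentrated, used crude
Reagents that add atoms: none
Why: In this dehydrative condensation of an arylacetaldehyde with a primary amine the first-formed imine 12 shifts to the aryl-conjugated secondary enamine 13 by imine–enamine tautomerism, and with one equivalent of amine at room temperature the aldehyde should react far faster than the indole carbamate.

Step 8
Reactants: 13 tert-butyl 3-[4-[(E)-2-(2,4-dimethoxybenzylamino)ethenyl]-2,3,5,6-tetramethoxyphenyl]-6-methoxyindole-1-carboxylate; 14 1,4-benzoquinone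
Product: 17 tert-butyl 3-[4-[1-(2,4-dimethoxybenzyl)-5-hydroxyindol-3-yl]-2,3,5,6-tetramethoxyphenyl]-6-methoxyindole-1-carboxylate, via hydroquinone Michael adduct 15 (not isolated), via quinone enamine 16 (not isolated)
Conditions: 14 (1.3 equiv), AcOH/CH3NO2 (1:4), rt, N2, slow addition of 13 to 14
Reagents that add atoms: none
Why: Proposed new method: the β-carbon of 13 should add to a ring C–H carbon of the quinone in a Michael reaction and after proton shifts give the 2,2-diarylethenamine hydroquinone 15, which the surplus quinone oxidises to 16; the N–H nitrogen, brought cis to the quinone ring by rotation through the imine tautomer, then attacks the neighbouring carbonyl carbon in a 5-exo-trig closure, water is lost, and the hydroquinone made earlier returns its two electrons to give the aromatic 5-hydroxyindole 17, so C3–C3a and N1–C7a arise in one flask in an overall redox-neutral equation. The closest known reaction type is the Nenitzescu 5-hydroxyindole synthesis from β-aminocrotonates or related enaminones and 1,4-benzoquinone, and what is new is an enamine with an aryl group and no acceptor at the attacking carbon and with hydrogen at the future C2. No stereocentre is formed. Regiochemistry is not in question, because the four C–H positions of 14 are equivalent and the untouched carbonyl can only end up at C5, para to nitrogen. The selectivity that is needed is closure through nitrogen rather than through the phenol oxygen of 15, which would lead on to a benzofuran-5-ol by loss of the amine: the secondary enamine keeps a nucleophilic N–H after C-attack, slow addition into excess quinone shortens the lifetime of 15 by rapid oxidation to 16, which has no phenol left, and acetic acid in nitromethane, the medium that favours indoles in the parent reaction, is too weak an acid to drive amine expulsion. The Boc group keeps the 6-methoxyindole from adding to the quinone through its C2 and should survive acetic acid at room temperature.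

Step 9
Reactants: 17 tert-butyl 3-[4-[1-(2,4-dimethoxybenzyl)-5-hydroxyindol-3-yl]-2,3,5,6-tetramethoxyphenyl]-6-methoxyindole-1-carboxylate
Product: 18 3-[4-(6-methoxy-1H-indol-3-yl)-2,3,5,6-tetramethoxyphenyl]-1H-indol-5-ol (CNP0234672.0)
Conditions: CF3CO2H/CH2Cl2 (1:1), anisole (20 equiv), 0 °C to rt
Reagents that add atoms: none
Why: In this acidolysis the carbamate loses isobutene and CO2, protonation of the benzylated indole at C3 lets the stabilised 2,4-dimethoxybenzyl cation leave nitrogen, and the large excess of anisole should capture that cation by Friedel–Crafts alkylation before it re-alkylates the product, while the aryl methyl ethers and the phenol are inert.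

**Compound list**
1 | 1,2,4,5-tetramethoxybenzene | COc1cc(OC)c(OC)cc1OC | starting material
2 | ethylene oxide | C1CO1 | starting material
3 | 2,3,5,6-tetramethoxyphenyllithium | [Li]c1c(OC)c(OC)cc(OC)c1OC | intermediate
4 | 2-(2,3,5,6-tetramethoxyphenyl)ethanol | OCCc1c(OC)c(OC)cc(OC)c1OC | intermediate
5 | 2-(4-bromo-2,3,5,6-tetramethoxyphenyl)ethanol | OCCc1c(OC)c(OC)c(Br)c(OC)c1OC | intermediate
6 | 6-methoxyindole | COc1ccc2cc[nH]c2c1 | starting material
7 | tert-butyl 6-methoxyindole-1-carboxylate | COc1ccc2ccn(C(=O)OC(C)(C)C)c2c1 | intermediate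
8 | tert-butyl 6-methoxy-3-(4,4,5,5-tetramethyl-1,3,2-dioxaborolan-2-yl)indole-1-carboxylate | COc1ccc2c(B3OC(C)(C)C(C)(C)O3)cn(C(=O)OC(C)(C)C)c2c1 | intermediate
9 | tert-butyl 3-[4-(2-hydroxyethyl)-2,3,5,6-tetramethoxyphenyl]-6-methoxyindole-1-carboxylate | COc1ccc2c(-c3c(OC)c(OC)c(CCO)c(OC)c3OC)cn(C(=O)OC(C)(C)C)c2c1 | intermediate
10 | tert-butyl 6-methoxy-3-[2,3,5,6-tetramethoxy-4-(2-oxoethyl)phenyl]indole-1-carboxylate | COc1ccc2c(-c3c(OC)c(OC)c(CC=O)c(OC)c3OC)cn(C(=O)OC(C)(C)C)c2c1 | intermediate
11 | 2,4-dimethoxybenzylamine | COc1ccc(CN)c(OC)c1 | starting material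
12 | tert-butyl 3-[4-[(2E)-2-(2,4-dimethoxybenzylimino)ethyl]-2,3,5,6-tetramethoxyphenyl]-6-methoxyindole-1-carboxylate (imine tautomer) | COc1ccc(C/N=C/Cc2c(OC)c(OC)c(-c3cn(C(=O)OC(C)(C)C)c4cc(OC)ccc34)c(OC)c2OC)c(OC)c1 | intermediate
13 | tert-butyl 3-[4-[(E)-2-(2,4-dimethoxybenzylamino)ethenyl]-2,3,5,6-tetramethoxyphenyl]-6-methoxyindole-1-carboxylate | COc1ccc(CN/C=C/c2c(OC)c(OC)c(-c3cn(C(=O)OC(C)(C)C)c4cc(OC)ccc34)c(OC)c2OC)c(OC)c1 | intermediate
14 | 1,4-benzoquinone | O=C1C=CC(=O)C=C1 | starting material
15 | tert-butyl 3-[4-[2-(2,4-dimethoxybenzylamino)-1-(2,5-dihydroxyphenyl)ethenyl]-2,3,5,6-tetramethoxyphenyl]-6-methoxyindole-1-carboxylate, drawn with nitrogen cis to the dihydroxyphenyl ring | COc1ccc(CN/C=C(\c2cc(O)ccc2O)c2c(OC)c(OC)c(-c3cn(C(=O)OC(C)(C)C)c4cc(OC)ccc34)c(OC)c2OC)c(OC)c1 | intermediate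
16 | tert-butyl 3-[4-[2-(2,4-dimethoxybenzylamino)-1-(3,6-dioxocyclohexa-1,4-dien-1-yl)ethenyl]-2,3,5,6-tetramethoxyphenyl]-6-methoxyindole-1-carboxylate, drawn with nitrogen cis to the quinone ring | COc1ccc(CN/C=C(\C2=CC(=O)C=CC2=O)c2c(OC)c(OC)c(-c3cn(C(=O)OC(C)(C)C)c4cc(OC)ccc34)c(OC)c2OC)c(OC)c1 | intermediate
17 | tert-butyl 3-[4-[1-(2,4-dimethoxybenzyl)-5-hydroxyindol-3-yl]-2,3,5,6-tetramethoxyphenyl]-6-methoxyindole-1-carboxylate | COc1ccc(Cn2cc(-c3c(OC)c(OC)c(-c4cn(C(=O)OC(C)(C)C)c5cc(OC)ccc45)c(OC)c3OC)c3cc(O)ccc32)c(OC)c1 | intermediate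
18 | 3-[4-(6-methoxy-1H-indol-3-yl)-2,3,5,6-tetramethoxyphenyl]-1H-indol-5-ol (CNP0234672.0) | COc1ccc2c(-c3c(OC)c(OC)c(-c4c[nH]c5ccc(O)cc45)c(OC)c3OC)c[nH]c2c1 | target

**Step count**
Total steps: 9.
Longest linear sequence: 7 steps (1, 2, 5, 6, 7, 8, 9; the branch 3, 4, 5, 6, 7, 8, 9 is equally long).

**Steps most likely to fail**

Step 8 (labelled step). Four processes may spoil it:
- closure of the Michael adduct through oxygen with expulsion of the amine;
- attack of the enamine nitrogen, or of amine freed by hydrolysis, on the quinone;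
- slow C-attack at the hindered β-carbon;
- further reaction of the electron-rich product with surplus quinone.

The fallback is a Fischer indole synthesis, which is known chemistry for arylacetaldehydes. It sets out from 10 and comes back at 18, bypassing steps 7 to 9. Condensation of 10 with 4-(benzyloxy)phenylhydrazine hydrochloride (NaOAc, EtOH, rt) should give the 4-(benzyloxy)phenylhydrazone F1. Warming in ethanolic HCl should bring about the [3,3]-sigmatropic shift and loss of ammonia. The para-substituted hydrazine allows only the 5-oxygenated indole. The same acid should strip the Boc group, giving the 5-O-benzyl ether of the target F2. Hydrogenolysis (H2, Pd/C, EtOAc/MeOH) then gives 18.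

Step 9. N-Debenzylation of the indole may be sluggish, the benzyl cation may re-alkylate the electron-rich hydroxyindole, and strong acid may oligomerise indoles with a free C2. The fallback replaces acidolysis by oxidative and basic cleavage. It sets out from 17 and comes back at 18. Acetylation (Ac2O, pyridine, rt) masks the phenol against oxidation and gives the 5-acetate F3. DDQ in CH2Cl2/H2O should remove the dimethoxybenzyl group as its aldehyde and give the N–H indole acetate F4. K2CO3 in MeOH then cleaves the acetate and the indole carbamate together by methanolysis to give 18.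

Step 5. Protodeboronation of the indolylboronate may outrun slow transmetalation at the doubly ortho-substituted arylpalladium species, and part of the Boc group may be lost in hot aqueous base. The fallback reverses the polarity of the partners in a water-free Negishi coupling. It sets out from 5 and 6 and comes back at 9.
- From 5: silylation (TBSCl, imidazole, DMF) gives the tert-butyldimethylsilyl ether F5. Bromine–lithium exchange (n-BuLi, THF, −78 °C) gives the aryllithium F6, and ZnCl2 converts it into the arylzinc chloride F7.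
- From 6: iodination (I2, KOH, DMF) gives 3-iodo-6-methoxyindole F8, which is protected at once (Boc2O, DMAP, CH2Cl2) as tert-butyl 3-iodo-6-methoxyindole-1-carboxylate F9.
- Coupling of F7 with F9 (Pd2(dba)3, SPhos, THF, 60 °C) should give the coupled silyl ether F10, and tetrabutylammonium fluoride in THF releases alcohol 9.

**Further compounds**
F1 | step 8 | tert-butyl 3-[4-[(2E)-2-[2-(4-benzyloxyphenyl)hydrazinylidene]ethyl]-2,3,5,6-tetramethoxyphenyl]-6-methoxyindole-1-carboxylate | COc1ccc2c(-c3c(OC)c(OC)c(C/C=N/Nc4ccc(OCc5ccccc5)cc4)c(OC)c3OC)cn(C(=O)OC(C)(C)C)c2c1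
F2 | step 8 | 5-benzyloxy-3-[4-(6-methoxy-1H-indol-3-yl)-2,3,5,6-tetramethoxyphenyl]-1H-indole | COc1ccc2c(-c3c(OC)c(OC)c(-c4c[nH]c5ccc(OCc6ccccc6)cc45)c(OC)c3OC)c[nH]c2c1
F3 | step 9 | tert-butyl 3-[4-[5-acetoxy-1-(2,4-dimethoxybenzyl)indol-3-yl]-2,3,5,6-tetramethoxyphenyl]-6-methoxyindole-1-carboxylate | COc1ccc(Cn2cc(-c3c(OC)c(OC)c(-c4cn(C(=O)OC(C)(C)C)c5cc(OC)ccc45)c(OC)c3OC)c3cc(OC(C)=O)ccc32)c(OC)c1
F4 | step 9 | tert-butyl 3-[4-(5-acetoxy-1H-indol-3-yl)-2,3,5,6-tetramethoxyphenyl]-6-methoxyindole-1-carboxylate | COc1ccc2c(-c3c(OC)c(OC)c(-c4c[nH]c5ccc(OC(C)=O)cc45)c(OC)c3OC)cn(C(=O)OC(C)(C)C)c2c1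
F5 | step 5 | [2-(4-bromo-2,3,5,6-tetramethoxyphenyl)ethoxy](tert-butyl)dimethylsilane | CC(C)(C)[Si](C)(C)OCCc1c(OC)c(OC)c(Br)c(OC)c1OC
F6 | step 5 | 4-[2-(tert-butyldimethylsilyloxy)ethyl]-2,3,5,6-tetramethoxyphenyllithium | [Li]c1c(OC)c(OC)c(CCO[Si](C)(C)C(C)(C)C)c(OC)c1OC
F7 | step 5 | 4-[2-(tert-butyldimethylsilyloxy)ethyl]-2,3,5,6-tetramethoxyphenylzinc chloride | Cl[Zn]c1c(OC)c(OC)c(CCO[Si](C)(C)C(C)(C)C)c(OC)c1OC
F8 | step 5 | 3-iodo-6-methoxyindole | COc1ccc2c(I)c[nH]c2c1
F9 | step 5 | tert-butyl 3-iodo-6-methoxyindole-1-carboxylate | COc1ccc2c(I)cn(C(=O)OC(C)(C)C)c2c1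
F10 | step 5 | tert-butyl 3-[4-[2-(tert-butyldimethylsilyloxy)ethyl]-2,3,5,6-tetramethoxyphenyl]-6-methoxyindole-1-carboxylate | COc1ccc2c(-c3c(OC)c(OC)c(CCO[Si](C)(C)C(C)(C)C)c(OC)c3OC)cn(C(=O)OC(C)(C)C)c2c1
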